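C2″ of the 5,7-dihydroxychromone is bonded to the fully substituted C1′ of the enedione ring, so C2″–C3″ can be carried as an ethynyl group on C1′ (no propargylic hydrogen), C4″ comes from CO, and the benzo ring C4a″–C8a″ comes from the symmetrical 2-iodophloroglucinol tris(methoxymethyl) ether. Carbonylative alkynylation forms C3″–C4″ and C4″–C4a″; the pyranone O1″–C2″ bond is closed afterwards.
The C1′ ethynyl group is made from an angular methyl ester by reduction, reoxidation and one-carbon homologation.
The cyclohexene ring (C12–C15, C6′, C1′) and its three stereocentres come from a catalyst-controlled [4+2] cycloaddition of a 7β-silyloxy-18-acetal labda-8(17),12E,14-triene with the ester-bearing para-quinone monoketal of methyl 2-hydroxy-4,5-dimethoxybenzoate.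
The labdatriene comes from a bicyclic 8-oxo 9-ester (C9 alkylation with a pentadienyl bromide, C7 hydroxylation, loss of the ester, C8 methylenation). The decalin comes from an epoxide-initiated bicyclization of a geranyl-derived epoxy β-keto ester, with absolute configuration from an asymmetric epoxidation; the C3 oxygen is removed and C18 is raised to a protected aldehyde.
Ring order: decalin ring A then ring B in one cascade, then the cyclohexene ring by cycloaddition (the enedione ring is the former arene), and the pyranone ring last.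

Key step: step 26

Numbering: labdane numbering for the decalin (C1–C10; C17 exocyclic methylene carbon on C8; C18 the 4α carbon; C19 the 4β methyl; C20 the 10β methyl), C11–C16 for the side chain, C1′–C6′ for the quinone-derived ring, C2″–C8a″ for the chromone. TBS = tert-butyldimethylsilyl, MOM = methoxymethyl.

Assumption: in step 20 the copper-bound keto ester is taken to react in the ester-endo geometry on the face left open by the (S,S)-ligand (square-planar chelate model); if a trial on a model diene shows the opposite facial sense, the (R,R)-ligand is used and nothing else changes.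

Step 1
Reactants: 1 geranyl acetate
Product: 2 (2E,6E)-8-hydroxy-3,7-dimethylocta-2,6-dien-1-yl acetate
Conditions: SeO2 (cat.), t-BuOOH, salicylic acid (cat.), CH2Cl2, rt
Reagents that add atoms: selenium dioxide, O=[Se]=O (oxygen donor, turned over by tert-butyl hydroperoxide, CC(C)(C)OO)
Why: Selenium dioxide allylic oxidation (ene reaction, then [2,3]-sigmatropic shift) should attack the (E)-methyl group of the terminal trisubstituted alkene, the 2,3-alkene being deactivated by the allylic acetate, so the carbon that becomes C18 is oxidised trans to the chain.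

Step 2
Reactants: 2 (2E,6E)-8-hydroxygeranyl acetate
Product: 3 (2E,6S,7S)-6,7-epoxy-8-hydroxy-3,7-dimethyloct-2-en-1-yl acetate
Conditions: Ti(OiPr)4 (10 mol %), L-(+)-diethyl tartrate (12 mol %), t-BuOOH, 4 Å molecular sieves, CH2Cl2, −20 °C
Reagents that add atoms: tert-butyl hydroperoxide, CC(C)(C)OO
Why: Sharpless asymmetric epoxidation of the (E)-allylic alcohol with the L-(+)-tartrate ligand should deliver oxygen to the face that gives the (6S,7S)-epoxide, which fixes the absolute configuration of the whole decalin.

Step 3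
Reactants: 3 epoxy alcohol
Product: 4 (2E,6S,7S)-8-(tert-butyldimethylsilyloxy)-6,7-epoxy-3,7-dimethyloct-2-en-1-yl acetate
Conditions: TBSCl, imidazole, CH2Cl2, 0 °C to rt
Reagents that add atoms: tert-butyldimethylsilyl chloride, CC(C)(C)[Si](C)(C)Cl
Why: Silylation of the primary alcohol masks it for the bromide and dianion steps and removes the risk of epoxide migration through the free alkoxide.

Step 4
Reactants: 4 silyl ether acetate
Product: 5 (2E,6S,7S)-8-(tert-butyldimethylsilyloxy)-6,7-epoxy-3,7-dimethyloct-2-en-1-ol
Conditions: K2CO3 (cat.), MeOH, 0 °C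
Reagents that add atoms: none
Why: Base-catalysed transesterification removes the acetate without touching the silyl ether or the trisubstituted epoxide.

Step 5
Reactants: 5 allylic alcohol
Product: 7 (2E,6S,7S)-1-bromo-8-(tert-butyldimethylsilyloxy)-6,7-epoxy-3,7-dimethyloct-2-ene, via allylic mesylate 6 (not isolated)
Conditions: MsCl, Et3N, THF, −40 °C; then LiBr, THF, 0 °C
Reagents that add atoms: lithium bromide, [Li+].[Br-]; methanesulfonyl chloride, CS(=O)(=O)Cl (its atoms stay only in 6)
Why: Mesylation and SN2 displacement by bromide at the primary allylic carbon should proceed without allylic transposition at temperatures at which the hindered epoxide is inert.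

Step 6
Reactants: 7 allylic bromide; 8 methyl acetoacetate
Product: 9 methyl (6E,10S,11S)-12-(tert-butyldimethylsilyloxy)-10,11-epoxy-7,11-dimethyl-3-oxododec-6-enoate
Conditions: 8, NaH then n-BuLi, THF, 0 °C; then 7, 0 °C
Reagents that add atoms: none
Why: γ-Alkylation of the acetoacetate dianion, whose terminal carbon is the more nucleophilic site, displaces the allylic bromide in SN2 fashion and keeps the E-alkene.

Step 7
Reactants: 9 epoxy β-keto ester
Product: 11 methyl 6-hydroxy-5-(hydroxymethyl)-5,8a-dimethyl-2-oxodecahydronaphthalene-1-carboxylate (3β-OH; 4α-CH2OH; 4β-CH3; 5α-H; 9α-H; 10β-CH3), via bicyclic 18-O-TBS ether 10 (not isolated)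
Conditions: SnCl4, CH2Cl2, −78 to −30 °C; aq. NaHCO3 work-up; crude 10, HF·pyridine, THF, 0 °C to rt
Reagents that add atoms: none
Why: Epoxide-initiated cation–olefin bicyclization terminated by the tin-chelated β-keto ester enol, in which anti opening of the epoxide at its tertiary carbon (inversion at C4, C3–O kept) and a chair–chair transition state on the E-alkene set C4, C5 and C10 (trans fusion, oxygenated C18 equatorial and α), the C9 ester settles equatorial by enolization, and fluoride then frees the C18 hydroxyl.

Step 8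
Reactants: 11 diol keto ester
Product: 12 cyclic 3β,18-thionocarbonate of 11
Conditions: 1,1′-thiocarbonyldiimidazole, 4-dimethylaminopyridine (cat.), toluene, 80 °C
Reagents that add atoms: 1,1′-thiocarbonyldiimidazole, S=C(n1ccnc1)n1ccnc1
Why: Thiocarbonyl transfer to the trans-diequatorial 1,3-diol should give the six-membered cyclic thionocarbonate, the usual outcome with 1,2- and 1,3-diols.

Step 9
Reactants: 12 cyclic thionocarbonate
Product: 14 methyl 5-(hydroxymethyl)-5,8a-dimethyl-2-oxodecahydronaphthalene-1-carboxylate (4α-CH2OH; 4β-CH3; 5α-H; 9α-H; 10β-CH3), via S-stannyl thiocarbonate 13 (not isolated)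
Conditions: Bu3SnH, AIBN (cat.), toluene, 110 °C; then K2CO3, MeOH/H2O, rt
Reagents that add atoms: none
Why: Barton–McCombie-type radical deoxygenation of a cyclic thionocarbonate, in which the stannyl radical adduct fragments towards the more stable secondary C3 radical (reduced by the stannane) and mild hydrolysis of the stannyl thiocarbonate left on the primary oxygen returns the C18 alcohol.

Step 10
Reactants: 15 (E)-3-methylpent-2-en-4-yn-1-ol
Product: 16 (E)-3-methylpenta-2,4-dien-1-ol
Conditions: H2 (1 atm), Pd/CaCO3–Pb(OAc)2 (Lindlar catalyst), quinoline, Et2O, 0 °C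
Reagents that add atoms: none
Why: Lindlar semi-hydrogenation reduces the terminal alkyne of the conjugated enyne to the vinyl group well before any alkene is touched and leaves the E-trisubstituted alkene as it is.

Step 11
Reactants: 16 dienol
Product: 17 (E)-5-bromo-3-methylpenta-1,3-diene
Conditions: PBr3, pyridine (cat.), Et2O, −20 °C
Reagents that add atoms: phosphorus tribromide, BrP(Br)Br
Why: Phosphorus tribromide converts the primary dienylic alcohol to the bromide at low temperature, and attack at either end of the 3-methylpentadienyl system gives the same constitution.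

Step 12
Reactants: 14 keto ester alcohol; 17 pentadienyl bromide
Product: 18 methyl 5-(hydroxymethyl)-5,8a-dimethyl-1-[(2E)-3-methylpenta-2,4-dien-1-yl]-2-oxodecahydronaphthalene-1-carboxylate (9α-dienylmethyl; 9β-CO2Me)
Conditions: K2CO3, acetone, 50 °C
Reagents that add atoms: none
Why: C-Alkylation of the β-keto ester enolate with a soft, reactive pentadienyl bromide enters anti to the angular C20 methyl, the neopentyl alcohol is not alkylated by carbonate, and the provisional C9 configuration is reset in step 17.

Step 13
Reactants: 18 alkylated keto ester alcohol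
Product: 19 the corresponding C18 aldehyde
Conditions: Dess–Martin periodinane, NaHCO3, CH2Cl2, rt
Reagents that add atoms: none
Why: Dess–Martin oxidation takes the neopentyl primary alcohol to an aldehyde that cannot enolize, while the diene and the ketone are inert.

Step 14
Reactants: 19 aldehyde
Product: 20 the C18 dimethyl acetal
Conditions: HC(OMe)3, MeOH, pyridinium p-toluenesulfonate (cat.), 40 °C
Reagents that add atoms: trimethyl orthoformate, COC(OC)OC; methanol, CO
Why: Acid-catalysed acetalization with orthoformate as water scavenger protects the aldehyde, whereas the C8 ketone, flanked by the quaternary C9, should not react.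

Step 15
Reactants: 20 acetal keto ester
Product: 21 the 7β-hydroxy ketone
Conditions: KN(SiMe3)2, THF, −78 °C; 2-(phenylsulfonyl)-3-phenyloxaziridine, −78 °C; aq. NH4Cl
Reagents that add atoms: 2-(phenylsulfonyl)-3-phenyloxaziridine, O=S(=O)(c1ccccc1)N1OC1c1ccccc1
Why: α-Hydroxylation of the potassium enolate with a sulfonyloxaziridine, C7 being the only enolizable position, and since the axial 9α-CH2 group is 1,3-diaxial to the α face of C7 the oxidant should enter from the β face and give the equatorial 7β-alcohol.

Step 16
Reactants: 21 hydroxy ketone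
Product: 22 the 7β-TBS ether
Conditions: TBSCl, imidazole, DMF, 35 °C
Reagents that add atoms: tert-butyldimethylsilyl chloride, CC(C)(C)[Si](C)(C)Cl
Why: Silylation under non-Lewis-acidic conditions protects the secondary alcohol without disturbing the dimethyl acetal.

Step 17
Reactants: 22 silyloxy keto ester
Product: 23 7β-(tert-butyldimethylsilyloxy)-8-oxo ketone with the 9β side chain (9α-H)
Conditions: LiCl, H2O, DMSO, 150 °C
Reagents that add atoms: none
Why: Krapcho dealkoxycarbonylation (chloride attack at the ester methyl, loss of CO2) and protonation of the resulting enolate from the α face, anti to the C20 methyl, leaves the side chain equatorial (9β), which is also the thermodynamic arrangement.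

Step 18
Reactants: 23 ketone
Product: 24 (12E)-7β-(tert-butyldimethylsilyloxy)-18,18-dimethoxylabda-8(17),12,14-triene
Conditions: Zn, CH2Br2, TiCl4, THF (reagent pre-formed at 0–5 °C); then 23, CH2Cl2, rt
Reagents that add atoms: dibromomethane, BrCBr
Why: Takai–Lombardo methylenation with the non-basic gem-dizinc/titanium reagent should convert the hindered, epimerizable α-silyloxy ketone to the exocyclic alkene without loss of configuration at C7 or C9.

Step 19
Reactants: 25 methyl 2-hydroxy-4,5-dimethoxybenzoate
Product: 26 methyl 3,3,4-trimethoxy-6-oxocyclohexa-1,4-diene-1-carboxylate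
Conditions: PhI(OAc)2, MeOH, 0 °C
Reagents that add atoms: methanol, CO
Why: Hypervalent-iodine oxidative dearomatization of the para-methoxyphenol in methanol gives the para-quinone monoketal, methanol adding at the carbon para to the phenol oxygen.

Step 20
Reactants: 24 labdatriene; 26 quinone monoketal ester
Product: 27 cis-fused cycloadduct with the methyl ester on C1′, C11 cis to that ester, (12R,1′R,6′R)
Conditions: [Cu((S,S)-t-Bu-box)](SbF6)2 (10 mol %), 4 Å molecular sieves, CH2Cl2, −40 to −10 °C
Reagents that add atoms: none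
Why: Catalytic asymmetric Diels–Alder reaction of a chelating 2-alkoxycarbonyl enone on divalent copper, in which the unsubstituted diene terminus C15 bonds to the β-carbon C6′ (the 1-alkyl substituent outweighing the 2-methyl group), the ester lies endo because the ketal carbon blocks the ring-endo approach (this places C11 cis to the ester and fuses the rings cis), and the tert-butyl groups of the ligand leave open only the face that leads to (12R,1′R,6′R).

Step 21
Reactants: 27 cycloadduct
Product: 28 diol with hydroxymethyl on C1′ and a C2′ carbinol (both C2′ epimers)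
Conditions: i-Bu2AlH, CH2Cl2, −78 to 0 °C; aq. KNaC4H4O6
Reagents that add atoms: none
Why: The aluminium hydride reduces the neopentyl ester to the primary alcohol and, unavoidably, the vinylogous-ester ketone to the allylic alcohol, which step 22 restores, and the neutral tartrate work-up keeps the acid-labile γ-hydroxy enol ether intact.

Step 22
Reactants: 28 diol
Product: 29 keto aldehyde (C2′ ketone, formyl group on C1′)
Conditions: Dess–Martin periodinane, NaHCO3, CH2Cl2, 0 °C to rt
Reagents that add atoms: none
Why: Buffered Dess–Martin oxidation returns the C2′ vinylogous-ester ketone and gives the neopentyl aldehyde, which has no α-hydrogen and so cannot epimerize C1′.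

Step 23
Reactants: 29 keto aldehyde
Product: 30 C1′ ethynyl core carrying the decalin (7-OTBS, C18 dimethyl acetal, C5′ dimethyl ketal)
Conditions: Me3SiCHN2, n-BuLi, THF, −78 °C; then 29, −78 to 0 °C
Reagents that add atoms: trimethylsilyldiazomethane, C[Si](C)(C)C=[N+]=[N-]
Why: Colvin rearrangement (Seyferth–Gilbert-type homologation), in which the lithiated silyldiazomethane adds to the aldehyde faster than to the hindered vinylogous ester, loss of silanolate gives the diazoalkene, and the alkylidene carbene rearranges by 1,2-hydride shift to the terminal alkyne, the aprotic low-temperature conditions avoiding alkoxide-induced deformylation of the β-keto aldehyde.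

Step 24
Reactants: 31 phloroglucinol
Product: 32 1,3,5-tris(methoxymethoxy)benzene
Conditions: MOMCl, i-Pr2NEt, CH2Cl2/DMF, 0 °C to rt
Reagents that add atoms: chloromethyl methyl ether, COCCl
Why: O-Alkylation of the three phenols with the chloromethyl ether under amine base gives the tris-acetal.

Step 25
Reactants: 32 tris-MOM ether
Product: 33 2-iodo-1,3,5-tris(methoxymethoxy)benzene
Conditions: n-BuLi, THF, 0 °C; I2, −78 °C to rt
Reagents that add atoms: iodine, II
Why: Directed ortho-lithiation between two methoxymethoxy groups and iodinolysis give one mono-iodide, since the three free ring positions are equivalent.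

Step 26
Reactants: 30 C1′ ethynyl core; 33 aryl iodide; 34 carbon monoxide
Product: 35 aryl alkynyl ketone that holds every chromone atom
Conditions: PdCl2(PPh3)2 (5 mol %), Et3N, CO (10 bar), THF, 60 °C
Reagents that add atoms: none
Why: Oxidative addition of 33 to zerovalent palladium (generated in situ from PdCl2(PPh3)2) is followed by migratory insertion of CO; the aroyl iodide complex of divalent palladium takes up the terminal alkyne of 30, Et3N removes the alkyne proton, and reductive elimination gives 35 with the new C3″–C4″ and C4″–C4a″ bonds. The closest known reaction type is the copper-free carbonylative Sonogashira coupling of aryl iodides with terminal alkynes to alkynyl ketones. No ring is closed and no stereocentre is formed; the existing centres, none of which enolizes under Et3N, are carried through. The selectivity needed is carbonylative over direct coupling: the electron-rich, doubly ortho-oxygenated aryl group migrates to CO quickly, CO pressure and the absence of copper disfavour direct alkynylation, and the neopentyl position of the alkyne on quaternary C1′ slows direct transfer and rules out alkyne–allene isomerization. Because 33 is symmetrical, either ortho oxygen can later close the pyranone, and the tertiary amine cannot add irreversibly to the ynone or to the vinylogous ester.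

Step 27
Reactants: 35 aryl alkynyl ketone
Product: 36 2,4,6-trihydroxyphenyl ynone with free 7-OH (ketal and acetal kept)
Conditions: HCl (1.25 M in dry MeOH), 0 °C to rt
Reagents that add atoms: none
Why: Acid-catalysed transacetalization in dry methanol cleaves the three aryl methoxymethyl ethers and the silyl ether, while the dimethyl ketal and dimethyl acetal only exchange degenerately with methanol and persist.

Step 28
Reactants: 36 trihydroxyphenyl ynone
Product: 37 5,7-dihydroxychromone with C5′ dimethyl ketal and C18 dimethyl acetal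
Conditions: K2CO3, acetone, rt
Reagents that add atoms: none
Why: Oxa-Michael addition of a phenoxide ortho to the ketone to C2″ of the ynone (6-endo-dig) and protonation give the 4-pyranone, the two ortho phenols being equivalent and C5′, still a ketal, keeping C6′ from epimerizing under base.

Step 29
Reactants: 37 chromone ketal acetal
Product: 38 dichrostachine H
Conditions: 1 M aq. HCl, THF, rt
Reagents that add atoms: water, O
Why: Mild aqueous acid hydrolyses the dimethyl ketal at C5′ and the dimethyl acetal at C18, while the vinylogous methyl ester and the allylic alcohol should persist at room temperature.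

Compound list
1 | geranyl acetate | CC(=O)OC/C=C(\C)CCC=C(C)C | starting material
2 | (2E,6E)-8-hydroxy-3,7-dimethylocta-2,6-dien-1-yl acetate | CC(=O)OC/C=C(\C)CC/C=C(\C)CO | intermediate
3 | (2E,6S,7S)-6,7-epoxy-8-hydroxy-3,7-dimethyloct-2-en-1-yl acetate | CC(=O)OC/C=C(\C)CC[C@@H]1O[C@@]1(C)CO | intermediate
4 | (2E,6S,7S)-8-(tert-butyldimethylsilyloxy)-6,7-epoxy-3,7-dimethyloct-2-en-1-yl acetate | CC(=O)OC/C=C(\C)CC[C@@H]1O[C@@]1(C)CO[Si](C)(C)C(C)(C)C | intermediate
5 | (2E,6S,7S)-8-(tert-butyldimethylsilyloxy)-6,7-epoxy-3,7-dimethyloct-2-en-1-ol | OC/C=C(\C)CC[C@@H]1O[C@@]1(C)CO[Si](C)(C)C(C)(C)C | intermediate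
6 | methanesulfonate of 5 (not isolated) | CS(=O)(=O)OC/C=C(\C)CC[C@@H]1O[C@@]1(C)CO[Si](C)(C)C(C)(C)C | intermediate
7 | (2E,6S,7S)-1-bromo-8-(tert-butyldimethylsilyloxy)-6,7-epoxy-3,7-dimethyloct-2-ene | BrC/C=C(\C)CC[C@@H]1O[C@@]1(C)CO[Si](C)(C)C(C)(C)C | intermediate
8 | methyl acetoacetate | COC(=O)CC(C)=O | starting material
9 | methyl (6E,10S,11S)-12-(tert-butyldimethylsilyloxy)-10,11-epoxy-7,11-dimethyl-3-oxododec-6-enoate | COC(=O)CC(=O)CC/C=C(\C)CC[C@@H]1O[C@@]1(C)CO[Si](C)(C)C(C)(C)C | intermediate
10 | trans-decalin β-keto ester, 3β-OH, 4α-CH2OTBS, 4β-CH3, 8-oxo, 9β-CO2Me, 10β-CH3 (not isolated) | O=C1CC[C@@H]2[C@](C)(CC[C@H](O)[C@@]2(C)CO[Si](C)(C)C(C)(C)C)[C@H]1C(=O)OC | intermediate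
11 | methyl 6-hydroxy-5-(hydroxymethyl)-5,8a-dimethyl-2-oxodecahydronaphthalene-1-carboxylate (3β-OH, 4α-CH2OH, 4β-CH3, 5α-H, 9α-H, 10β-CH3) | O=C1CC[C@@H]2[C@](C)(CC[C@H](O)[C@@]2(C)CO)[C@H]1C(=O)OC | intermediate
12 | cyclic 3β,18-thionocarbonate of 11 | O=C1CC[C@@H]2[C@](C)(CC[C@@H]3OC(=S)OC[C@@]23C)[C@H]1C(=O)OC | intermediate
13 | 3-deoxy 18-O-[(tributylstannylthio)carbonyl] keto ester (not isolated) | O=C1CC[C@@H]2[C@](C)(CCC[C@@]2(C)COC(=O)S[Sn](CCCC)(CCCC)CCCC)[C@H]1C(=O)OC | intermediate
14 | methyl 5-(hydroxymethyl)-5,8a-dimethyl-2-oxodecahydronaphthalene-1-carboxylate (4α-CH2OH, 4β-CH3, 5α-H, 9α-H, 10β-CH3) | O=C1CC[C@@H]2[C@](C)(CCC[C@@]2(C)CO)[C@H]1C(=O)OC | intermediate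
15 | (E)-3-methylpent-2-en-4-yn-1-ol | OC/C=C(\C)C#C | starting material
16 | (E)-3-methylpenta-2,4-dien-1-ol | OC/C=C(\C)C=C | intermediate
17 | (E)-5-bromo-3-methylpenta-1,3-diene | BrC/C=C(\C)C=C | intermediate
18 | C9-alkylated keto ester, 9α-[(2E)-3-methylpenta-2,4-dienyl], 9β-CO2Me, 18-OH | O=C1CC[C@@H]2[C@](C)(CCC[C@@]2(C)CO)[C@]1(C(=O)OC)C/C=C(\C)C=C | intermediate
19 | C18 aldehyde of 18 | O=C1CC[C@@H]2[C@](C)(CCC[C@@]2(C)C=O)[C@]1(C(=O)OC)C/C=C(\C)C=C | intermediate
20 | C18 dimethyl acetal of 19 | O=C1CC[C@@H]2[C@](C)(CCC[C@@]2(C)C(OC)OC)[C@]1(C(=O)OC)C/C=C(\C)C=C | intermediate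
21 | 7β-hydroxy derivative of 20 | O=C1[C@@H](O)C[C@@H]2[C@](C)(CCC[C@@]2(C)C(OC)OC)[C@]1(C(=O)OC)C/C=C(\C)C=C | intermediate
22 | 7β-TBS ether of 21 | O=C1[C@@H](O[Si](C)(C)C(C)(C)C)C[C@@H]2[C@](C)(CCC[C@@]2(C)C(OC)OC)[C@]1(C(=O)OC)C/C=C(\C)C=C | intermediate
23 | 7β-(tert-butyldimethylsilyloxy)-18,18-dimethoxy-8-oxo-17-norlabda-12E,14-diene (9α-H) | O=C1[C@@H](O[Si](C)(C)C(C)(C)C)C[C@@H]2[C@](C)(CCC[C@@]2(C)C(OC)OC)[C@H]1C/C=C(\C)C=C | intermediate
24 | (12E)-7β-(tert-butyldimethylsilyloxy)-18,18-dimethoxylabda-8(17),12,14-triene | C=C1[C@@H](O[Si](C)(C)C(C)(C)C)C[C@@H]2[C@](C)(CCC[C@@]2(C)C(OC)OC)[C@H]1C/C=C(\C)C=C | intermediate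
25 | methyl 2-hydroxy-4,5-dimethoxybenzoate | COC(=O)c1cc(OC)c(OC)cc1O | starting material
26 | methyl 3,3,4-trimethoxy-6-oxocyclohexa-1,4-diene-1-carboxylate | COC(=O)C1=CC(OC)(OC)C(OC)=CC1=O | intermediate
27 | cis-fused cycloadduct, C1′ methyl ester, (12R,1′R,6′R) | C=C1[C@@H](O[Si](C)(C)C(C)(C)C)C[C@@H]2[C@](C)(CCC[C@@]2(C)C(OC)OC)[C@H]1C[C@@H]1C(C)=CC[C@H]2C(OC)(OC)C(OC)=CC(=O)[C@@]12C(=O)OC | intermediate
28 | diol, C1′ hydroxymethyl and C2′ carbinol (C2′ unassigned, both epimers) | C=C1[C@@H](O[Si](C)(C)C(C)(C)C)C[C@@H]2[C@](C)(CCC[C@@]2(C)C(OC)OC)[C@H]1C[C@@H]1C(C)=CC[C@H]2C(OC)(OC)C(OC)=CC(O)[C@@]12CO | intermediate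
29 | keto aldehyde, C1′ formyl | C=C1[C@@H](O[Si](C)(C)C(C)(C)C)C[C@@H]2[C@](C)(CCC[C@@]2(C)C(OC)OC)[C@H]1C[C@@H]1C(C)=CC[C@H]2C(OC)(OC)C(OC)=CC(=O)[C@@]12C=O | intermediate
30 | C1′ ethynyl core with decalin attached | C=C1[C@@H](O[Si](C)(C)C(C)(C)C)C[C@@H]2[C@](C)(CCC[C@@]2(C)C(OC)OC)[C@H]1C[C@@H]1C(C)=CC[C@H]2C(OC)(OC)C(OC)=CC(=O)[C@@]12C#C | intermediate
31 | phloroglucinol | Oc1cc(O)cc(O)c1 | starting material
32 | 1,3,5-tris(methoxymethoxy)benzene | COCOc1cc(OCOC)cc(OCOC)c1 | intermediate
33 | 2-iodo-1,3,5-tris(methoxymethoxy)benzene | COCOc1cc(OCOC)cc(OCOC)c1I | intermediate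
34 | carbon monoxide | [C-]#[O+] | starting material
35 | aryl alkynyl ketone (2,4,6-tris(methoxymethoxy)benzoyl on the C1′ alkyne) | C=C1[C@@H](O[Si](C)(C)C(C)(C)C)C[C@@H]2[C@](C)(CCC[C@@]2(C)C(OC)OC)[C@H]1C[C@@H]1C(C)=CC[C@H]2C(OC)(OC)C(OC)=CC(=O)[C@@]12C#CC(=O)c1c(OCOC)cc(OCOC)cc1OCOC | intermediate
36 | 2,4,6-trihydroxyphenyl ynone, 7-OH free | C=C1[C@@H](O)C[C@@H]2[C@](C)(CCC[C@@]2(C)C(OC)OC)[C@H]1C[C@@H]1C(C)=CC[C@H]2C(OC)(OC)C(OC)=CC(=O)[C@@]12C#CC(=O)c1c(O)cc(O)cc1O | intermediate
37 | 5,7-dihydroxychromone with C5′ dimethyl ketal and C18 dimethyl acetal | C=C1[C@@H](O)C[C@@H]2[C@](C)(CCC[C@@]2(C)C(OC)OC)[C@H]1C[C@@H]1C(C)=CC[C@H]2C(OC)(OC)C(OC)=CC(=O)[C@@]12c1cc(=O)c2c(O)cc(O)cc2o1 | intermediate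
38 | dichrostachine H | C=C1[C@@H](O)C[C@@H]2[C@](C)(CCC[C@@]2(C)C=O)[C@H]1C[C@@H]1C(C)=CC[C@H]2C(=O)C(OC)=CC(=O)[C@@]12c1cc(=O)c2c(O)cc(O)cc2o1 | target

Total step count: 29.
Longest linear sequence: 24 steps (steps 1–9, 12–18, 20–23, 26–29).

Steps most likely to fail

Step 20 (cycloaddition). The stereocentres of the diene are remote, so facial discrimination rests on the catalyst alone. Bonding of the substituted terminus C12 to C6′ (wrong regiochemistry), an ene reaction of the exocyclic alkene, and Lewis-acid ionization of the ketal can all compete. The fallback replaces catalyst control by auxiliary control; it sets out from 25 and 24 and comes back at 28. Saponification of 25 (LiOH, aq. THF) gives 2-hydroxy-4,5-dimethoxybenzoic acid F1. Esterification with 8-phenylmenthol (antipode chosen for the (12R,1′R,6′R) cycloadduct; N,N′-dicyclohexylcarbodiimide, 4-dimethylaminopyridine) gives 8-phenylmenthyl 2-hydroxy-4,5-dimethoxybenzoate F2. Oxidation with PhI(OAc)2 in MeOH, as in step 19, gives the 8-phenylmenthyl quinone monoketal ester F3. Cycloaddition with 24 under ZnCl2 (chelated keto ester, one face covered by the phenyl ring of the auxiliary) should give the 8-phenylmenthyl ester cycloadduct F4, freed from any facial isomer by chromatography. i-Bu2AlH, as in step 21, then reduces the auxiliary ester and the ketone to 28 and the auxiliary alcohol is recovered. Which antipode of the auxiliary is matched is settled on a model diene.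

Step 7 (polyene cyclization). The opened epoxide may undergo hydride shift to a ketone, the cascade may stop after the first ring, or the C10 cation may be captured by the keto oxygen in place of carbon. The fallback uses a stronger carbon terminator; it sets out from 9 and comes back at 11. Treatment of 9 with TBSOTf and Et3N gives its silyl enol ether, methyl (2Z,6E,10S,11S)-3,12-bis(tert-butyldimethylsilyloxy)-10,11-epoxy-7,11-dimethyldodeca-2,6-dienoate F5. MeAlCl2 in CH2Cl2 at −78 °C then opens the epoxide and the enol silane closes ring B through carbon (Mukaiyama-type termination). The enol silyl group is lost on work-up to give 10, which HF·pyridine converts to 11 as in step 7.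

Step 26 (key step). Coupling may occur without uptake of CO (direct alkynylation), oxidative addition and acyl transfer may be sluggish at the doubly ortho-substituted arene, or the hindered alkyne may homocouple. The fallback is acetylide addition and oxidation without CO; it sets out from 32 and 30 and comes back at 35. Lithiation of 32 (n-BuLi, THF) and formylation with DMF gives 2,4,6-tris(methoxymethoxy)benzaldehyde F6. The lithium acetylide of 30 (LiN(SiMe3)2, THF, −78 °C; the non-enolizable, hindered C2′ ketone is left alone) adds to F6 to give the propargylic alcohol F7 as a mixture of carbinol epimers. MnO2 in CH2Cl2 oxidizes F7 to 35.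

Further compounds
F1 | step 20 | 2-hydroxy-4,5-dimethoxybenzoic acid | OC(=O)c1cc(OC)c(OC)cc1O
F2 | step 20 | 8-phenylmenthyl 2-hydroxy-4,5-dimethoxybenzoate (one enantiomer; configuration of the auxiliary not encoded in the SMILES of F2–F4) | CC(C)(c1ccccc1)C1CCC(C)CC1OC(=O)c1cc(OC)c(OC)cc1O
F3 | step 20 | 8-phenylmenthyl 3,3,4-trimethoxy-6-oxocyclohexa-1,4-diene-1-carboxylate | CC(C)(c1ccccc1)C1CCC(C)CC1OC(=O)C1=CC(OC)(OC)C(OC)=CC1=O
F4 | step 20 | cis-fused cycloadduct with the 8-phenylmenthyl ester on C1′ | C=C1[C@@H](O[Si](C)(C)C(C)(C)C)C[C@@H]2[C@](C)(CCC[C@@]2(C)C(OC)OC)[C@H]1C[C@@H]1C(C)=CC[C@H]2C(OC)(OC)C(OC)=CC(=O)[C@@]12C(=O)OC1CC(C)CCC1C(C)(C)c1ccccc1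
F5 | step 7 | methyl (2Z,6E,10S,11S)-3,12-bis(tert-butyldimethylsilyloxy)-10,11-epoxy-7,11-dimethyldodeca-2,6-dienoate | COC(=O)/C=C(\O[Si](C)(C)C(C)(C)C)CC/C=C(\C)CC[C@@H]1O[C@@]1(C)CO[Si](C)(C)C(C)(C)C
F6 | step 26 | 2,4,6-tris(methoxymethoxy)benzaldehyde | COCOc1cc(OCOC)c(C=O)c(OCOC)c1
F7 | step 26 | propargylic alcohol from 30 and F6 (carbinol unassigned, both epimers) | C=C1[C@@H](O[Si](C)(C)C(C)(C)C)C[C@@H]2[C@](C)(CCC[C@@]2(C)C(OC)OC)[C@H]1C[C@@H]1C(C)=CC[C@H]2C(OC)(OC)C(OC)=CC(=O)[C@@]12C#CC(O)c1c(OCOC)cc(OCOC)cc1OCOC
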